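Abbreviations used throughout: prenyl = 3-methylbut-2-en-1-yl; TIPS = triisopropylsilyl; pin = pinacolato; Cp = cyclopentadienyl. Isoflavan numbering: pyran O1, C2, C3, C4; benzo ring A C4a–C8a; quinone ring B C1'–C6'.

## Analysis of the target

The target (38) is an isoflavanquinone: a chroman (ring A fused to the pyran ring) that carries a 2-hydroxy-1,4-benzoquinone (ring B) at C3. Ring A has methoxy groups at C5 and C7, a prenyl group between them at C6, and hydrogen only at C8. Ring B has carbonyls at C2' and C5', a hydroxyl at C4', a prenyl group at C3' and hydrogen at C6'. C3 is the only stereocentre, (R), and lies between two methylene groups, so no neighbouring group can direct its formation. The hydroxyquinone is a vinylogous acid, sensitive to base, nucleophiles and reductants, and C3–H is vinylogously alpha to its carbonyls, so the quinone must appear last and near neutral pH. The two trisubstituted alkenes exclude hydrogenation, strong acid and electrophilic oxidants, and ring A is electron-rich enough to suffer from one-electron oxidants. The hard points are therefore the isolated stereocentre, the placing of the ring A prenyl group at C6 and not C8, and the contiguous C1'–C4' substitution of ring B. The strategy rests on one feature: without the C5' oxygen, ring B is a resorcinol with oxygen at C2' and C4', the prenyl group between them at C3' and the chroman at C1'. This is the pattern formed when a vinylketene is joined to a siloxyalkyne.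

## Retrosynthetic reasoning

**Quinone oxygen (C5'–O).** The last bond cut is the C5'–O bond of 38, which leaves resorcinol 36. Its C5' is para to the C2' hydroxyl and ortho to the C4' hydroxyl, so oxidation with nitrosodisulfonate 37 from either phenol leads to the same hydroxyquinone. Doing this last keeps the sensitive quinone out of all other steps. Resorcinol 36 comes from its 4'-O-silyl ether 35 by desilylation; the silyl group is the residue of the ring-forming step, not an added protecting group.

**Ring B (C5'–C6', C2'–C3', C4'–C5', C1'–C2').** Ring B of 35 is cut into diazo ketone 23 and siloxyalkyne 30. Compound 23 supplies C2', C5', C6' and C1' with the intact chroman; 30 supplies C3' with its prenyl group and C4' with its oxygen. Cutting here rather than at C3–C1' avoids coupling a stereodefined secondary carbon to a 2,6-disubstituted electron-rich arene, and avoids ring B protecting groups that would have to be removed beside a prenyl group. The forward reaction must convert 23 into vinylketene 31, add 30 in one orientation (32) and electrocyclise (33, 34) to the phenol, with C3 only a spectator on the alkene terminus.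

**Siloxyalkyne 30.** The triple bond is traced to the carbonyl carbon of ester 26 and the carbon of dibromomethane 27 (ester-to-ynolate homologation through 28 and 29), with silyl chloride 2 capping the oxygen. Ester 26 is made from acid 24 and iodoethane 25. The prenyl chain is present from the start, so ring B never has to be allylated.

**Diazo ketone 23.** The diazo group is added last, by diazo transfer from azide 21 to methyl ketone 20 via activated diketone 22, because a diazo ketone would not survive organometallic steps. Enone 20 is cut between its carbonyl carbon and the alkene (the future C2' and C6'), giving alkyne 17 and acetyl chloride 18. Hydrozirconation (19) sets the E geometry in one step and avoids an aldehyde at C3, which would be prone to epimerisation and to beta-elimination of the ring oxygen.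

**C3–C1' bond.** Alkyne 17 comes from bromoalkene 16 by elimination, and 16 from boronate 13 and vinyl bromide 14 by a boron-to-carbon 1,2-shift through ate complex 15. Such shifts transfer the configuration of the C–B carbon with retention, so the C–C bond at the lone stereocentre is made stereospecifically.

**C3–B bond and the stereocentre.** Boronate 13 is traced to chromene 11 and diboron 12. The styrene-type C3=C4 bond is the one handle the chroman offers for enantioface-selective addition. A copper–boryl addition puts boron at C3, away from the arene, under control of a chiral ligand.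

**Pyran ring (C4–C4a).** Chromene 11 is opened to propargyl ether 9 (forward via allenylphenol 10). Ether 9 is made from silyl ether 6 and propargyl bromide 7 through phenoxide 8. The arene of 9 is symmetric, so both ortho carbons are equivalent and only one chromene can form.

**Ring A prenyl group.** The C6–prenyl bond is cut at silyl ether 6, which goes back to 3 and prenyl bromide 4 (via aryllithium 5), and then to 3,5-dimethoxyphenol 1 and 2. Placing the prenyl group between the two methoxy groups before the pyran ring exists removes the C6/C8 ambiguity of a 5,7-dimethoxychroman.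

## Alternatives that were turned down

**Alternative 1: three-component conjunctive coupling.**
- **Disconnection:** C3–C1' and C4–C4a are cut together, leaving vinylboronic pinacol ester A1 between ring B aryllithium A2 and ring A aryl triflate A3.
- **Forward key step:** A2 adds to A1 to give an ate complex. A chiral bisphosphine–palladium catalyst (Pd(OAc)2 with a ferrocenyl bisphosphine) inserts into A3 and binds the alkene. The ring B aryl group shifts from boron to the alpha carbon while palladium delivers ring A to the beta carbon. The product is secondary boronate A4, with boron at the future C3 and no ring closed.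
- **For:** it is the most convergent plan. Both arenes and the stereocentre are joined in one catalytic step, and enantiocontrol in aryl-migrating conjunctive couplings is well founded. On convergence and on directness of the asymmetric step it is stronger than the chosen route.
- **Against:** A3 is a 2,6-disubstituted, very electron-rich electrophile and the migrating aryl group is itself ortho-substituted, so both oxidative addition and the metallate shift are hindered. A4 still lacks C2, so a one-carbon homologation, oxidation, acidic acetal removal beside a prenyl group and a ring closure follow. Ring B then arrives as a 2,4,5-trimethoxyarene that must be oxidatively demethylated (Ce(NH4)2(NO3)6) in the presence of electron-rich ring A and two prenyl groups, and the remaining quinone methyl ether must be cleaved.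
- **Comparison:** about six or seven steps follow its key step, against two here. The chosen route builds ring B at the correct oxidation pattern with one fluoride-labile silyl group and no ring B methyl ether.

**Alternative 2: quinone–chromene [3+2] annulation, then reductive opening.**
- **Disconnection:** the C3–C1' bond and a temporary C4–O bond, giving chromene 11 and 2-methoxy-3-prenyl-1,4-benzoquinone A5.
- **Forward key step:** A5 is bound to a chiral complex of tetravalent titanium, TiCl2(TADDOLate). C3 of 11 attacks the unsubstituted C5 of A5, and the benzylic cation at C4 is trapped by the adjacent quinone oxygen. This closes a cis-fused dihydrofuran and gives pterocarpan A6.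
- **For:** it is the shortest route on paper. It uses 11 directly, brings all three ring B oxygens at once and sets C3 in the ring-joining step. In step count it is stronger than the chosen route.
- **Against:** a strong Lewis acid must coexist with two prenyl groups and a highly ionisable, electron-rich chromene. Facial control depends on two-point binding of the methoxyquinone, which the neighbouring 3-prenyl group perturbs, and [2+2] and [5+2] modes compete. The benzylic C4–O bond must then be cleaved reductively without hydrogenating the prenyl groups, and the quinone methyl ether must still be removed.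
- **Comparison:** the chosen route needs no Lewis acid and no reduction, and its regiochemistry follows from alkyne polarisation rather than catalyst binding.

**Alternative 3: aminocatalytic ortho-quinone methide annulation.**
- **Disconnection:** C3–C4 and O1–C2, giving arylacetaldehyde A7 and sulfone A8.
- **Forward key step:** a chiral secondary amine converts A7 into its enamine. Base releases ortho-quinone methide A9 from A8. The enamine alpha carbon adds to the methide carbon, and the phenoxide closes on the aldehyde to give lactol A10 as an anomeric mixture.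
- **For:** it is metal-free and mild, and it forms the pyran ring and C3 together from two simple pieces. It is stronger than the chosen route in operational simplicity.
- **Against:** A7 is a self-condensing, electron-rich arylacetaldehyde. C3 in A10 is benzylic and alpha to a masked aldehyde, so it can epimerise through the open form. A9 is stabilised by three donor groups and is therefore a weak electrophile. The lactol carbon needs further steps to become a CH2 group, and ring B again requires trimethoxyarene-to-hydroxyquinone unmasking.
- **Comparison:** the chosen route keeps C3 away from any enolisable carbonyl until the final oxidation and delivers ring B without methyl ethers.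

Key step: step 12

Assumption: the facial sense of the copper catalyst in step 5 cannot be predicted with certainty for this chromene. The ligand antipode giving (3S)-13 is chosen after oxidising a sample of 13 to the chroman-3-ol and assigning its configuration.

## Route

Step 1
Reactants: 1 3,5-dimethoxyphenol; 2 chlorotriisopropylsilane
Product: 3 (3,5-dimethoxyphenoxy)triisopropylsilane
Conditions: imidazole, DMF, rt
Reagents that add atoms: chlorotriisopropylsilane, CC(C)[Si](Cl)(C(C)C)C(C)C
Why: Imidazole-promoted O-silylation; the bulky, weakly coordinating TIPS ether leaves the next metalation to the two methoxy groups.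

Step 2
Reactants: 3 (3,5-dimethoxyphenoxy)triisopropylsilane; 4 prenyl bromide
Product: 6 (3,5-dimethoxy-4-prenylphenoxy)triisopropylsilane, via aryllithium 5 (not isolated)
Conditions: n-BuLi, TMEDA, THF, 0 °C; then CuI (10 mol%), 4, −78 °C to rt
Reagents that add atoms: prenyl bromide, CC(C)=CCBr
Why: Directed ortho-metalation at the carbon flanked by both methoxy groups (the silyl ether neither coordinates lithium nor leaves room beside it), then copper-catalysed allylic substitution at the primary carbon of 4 to give the linear prenyl group.

Step 3
Reactants: 6 (3,5-dimethoxy-4-prenylphenoxy)triisopropylsilane; 7 propargyl bromide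
Product: 9 1,3-dimethoxy-2-prenyl-5-(prop-2-ynyloxy)benzene, via ammonium phenoxide 8 (not isolated)
Conditions: Bu4NF (1.05 equiv), THF, 0 °C; then 7, rt
Reagents that add atoms: propargyl bromide, C#CCBr
Why: Fluoride cleaves the aryl silyl ether and the naked phenoxide 8 is alkylated in the same flask (Williamson ether synthesis).

Step 4
Reactants: 9 1,3-dimethoxy-2-prenyl-5-(prop-2-ynyloxy)benzene
Product: 11 5,7-dimethoxy-6-prenyl-2H-chromene, via allenylphenol 10 (not isolated)
Conditions: PhNEt2, 210 °C
Reagents that add atoms: none
Why: Aromatic propargyl Claisen rearrangement gives 10 after enolisation; a 1,5-hydrogen shift and oxa-6π electrocyclisation then close the pyran ring. The two ortho positions of 9 are equivalent, so one chromene results.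

Step 5
Reactants: 11 5,7-dimethoxy-6-prenyl-2H-chromene; 12 bis(pinacolato)diboron
Product: 13 2-[(3S)-5,7-dimethoxy-6-prenylchroman-3-yl]-4,4,5,5-tetramethyl-1,3,2-dioxaborolane
Conditions: CuCl (5 mol%), Ph-BPE (6 mol%, antipode chosen for 3S), NaOt-Bu (10 mol%), MeOH (2 equiv), THF, rt
Reagents that add atoms: bis(pinacolato)diboron, CC1(C)OB(OC1(C)C)B1OC(C)(C)C(C)(C)O1
Why: Enantioselective protoboration with a boryl complex of monovalent copper: syn borylcupration of the styrene-type C3=C4 bond puts copper at benzylic C4 and boron at C3, and methanol protonates the C–Cu bond. The chiral bisphosphine on copper selects the alkene face and so sets C3; the prenyl alkene is unactivated and does not react.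

Step 6
Reactants: 13 (3S)-boronate; 14 vinyl bromide
Product: 16 (3S)-3-(1-bromovinyl)-5,7-dimethoxy-6-prenylchroman, via boron ate complex 15 (not isolated)
Conditions: 14, LiN(i-Pr)2, THF, −78 °C (carbenoid formed in the presence of 13); then I2, MeOH, −78 to 0 °C; NaOMe
Reagents that add atoms: vinyl bromide, C=CBr
Why: Zweifel-type olefination: the alpha-lithiated vinyl bromide adds to boron to give 15, iodine activates the alkene and triggers 1,2-migration of the chromanyl group from boron to carbon with retention at C3, and methoxide-induced anti elimination of boron and iodine releases the bromoalkene.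

Step 7
Reactants: 16 (3S)-3-(1-bromovinyl)-5,7-dimethoxy-6-prenylchroman
Product: 17 (3R)-3-ethynyl-5,7-dimethoxy-6-prenylchroman
Conditions: Bu4NF·3H2O, DMF, 60 °C
Reagents that add atoms: none
Why: Fluoride-mediated dehydrobromination of a 2-bromo-1-alkene to the terminal alkyne; the base is too weak to remove the propargylic C3 hydrogen, so the configuration is kept (the descriptor changes only through priorities).

Step 8
Reactants: 17 (3R)-3-ethynyl-5,7-dimethoxy-6-prenylchroman; 18 acetyl chloride
Product: 20 (E)-4-[(3R)-5,7-dimethoxy-6-prenylchroman-3-yl]but-3-en-2-one, via alkenylzirconocene 19 (not isolated)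
Conditions: Cp2Zr(H)Cl, THF, rt; then CuBr·SMe2 (10 mol%), 18, 0 °C
Reagents that add atoms: acetyl chloride, CC(=O)Cl
Why: syn-Hydrozirconation of the terminal alkyne puts zirconium on the terminal carbon and fixes the E geometry in 19; copper-catalysed acylation then proceeds with retention of alkene geometry. The trisubstituted prenyl alkene is hydrozirconated far more slowly.

Step 9
Reactants: 20 (E)-enone; 21 4-acetamidobenzenesulfonyl azide
Product: 23 (E)-1-diazo-4-[(3R)-5,7-dimethoxy-6-prenylchroman-3-yl]but-3-en-2-one, via trifluoroacetyl diketone 22 (not isolated)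
Conditions: LiN(SiMe3)2, THF, −78 °C; CF3CO2CH2CF3; then 21, Et3N, H2O, MeCN, rt
Reagents that add atoms: 4-acetamidobenzenesulfonyl azide, CC(=O)Nc1ccc(cc1)S(=O)(=O)N=[N+]=[N-]
Why: Detrifluoroacetylative diazo transfer: kinetic deprotonation of the methyl group, Claisen-type trifluoroacetylation to 22, then diazo transfer with loss of the trifluoroacetyl group. Deprotonation at −78 °C at the methyl group, not at the gamma carbon C3, preserves the stereocentre.

Step 10
Reactants: 24 4-methylpent-3-enoic acid; 25 iodoethane
Product: 26 ethyl 4-methylpent-3-enoate
Conditions: K2CO3, DMF, rt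
Reagents that add atoms: iodoethane, CCI
Why: Carboxylate O-alkylation under weakly basic conditions; acid-catalysed esterification is avoided because this acid lactonises onto its trisubstituted alkene.

Step 11
Reactants: 26 ethyl 4-methylpent-3-enoate; 27 dibromomethane; 2 chlorotriisopropylsilane
Product: 30 triisopropyl[(5-methylhex-4-en-1-yn-1-yl)oxy]silane, via dibromo enolate 28 (not isolated), via lithium ynolate 29 (not isolated)
Conditions: 27, lithium 2,2,6,6-tetramethylpiperidide (2.2 equiv), THF, −78 °C; n-BuLi, −78 °C to rt; then 2, −78 °C to rt
Reagents that add atoms: dibromomethane, BrCBr; chlorotriisopropylsilane, CC(C)[Si](Cl)(C(C)C)C(C)C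
Why: Kowalski ester homologation: the lithium carbenoid from 27 substitutes the ethoxy group and the ketone is deprotonated to 28; bromine–lithium exchange and 1,2-shift of the prenyl-bearing carbon give ynolate 29, which is silylated on oxygen by the bulky chloride 2.

Step 12
Reactants: 23 (E)-diazo ketone; 30 siloxyalkyne
Product: 35 6-[(3R)-5,7-dimethoxy-6-prenylchroman-3-yl]-2-prenyl-3-(triisopropylsiloxy)phenol, via vinylketene 31 (not isolated), via vinylcyclobutenone 32 (not isolated), via dienylketene 33 (not isolated), via cyclohexadienone 34 (not isolated)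
Conditions: 30 (2 equiv), hν (medium-pressure Hg lamp, Pyrex filter), ClCH2CH2Cl, rt; then 80 °C
Reagents that add atoms: none
Why: Irradiation expels dinitrogen from 23 and the alkenyl group migrates from the carbonyl carbon to the former diazo carbon (photochemical Wolff rearrangement, C5'–C6' bond), giving vinylketene 31. The electron-rich alkyne 30 adds across the ketene C=C bond in a polar [2+2] step: its nucleophilic, prenyl-bearing carbon attacks the ketene carbonyl carbon (C2'–C3') and its oxygen-bearing carbon bonds to the ketene alpha carbon (C4'–C5'), so vinylcyclobutenone 32 has the prenyl group next to the carbonyl. On warming, 32 undergoes reversible 4π electrocyclic opening to dienylketene 33; the isomer with the alkenyl arm turned inward closes by thermal disrotatory 6π electrocyclisation (C1'–C2' bond, six-membered ring) to cyclohexadienone 34, which enolises to phenol 35. This is the Danheiser benzannulation in its diazo ketone variant, known with siloxyalkynes to give resorcinol monosilyl ethers. No stereocentre is created: the transiently sp3 ring carbons of 32 and 34 end up aromatic, and C3 remains an sp3 substituent on the alkene terminus throughout. The step needs one orientation in the [2+2] event, which the polarisation of the siloxyalkyne secures; it needs the ketene to choose the alkyne over the prenyl alkenes, which the far higher ketenophilicity of an ynol ether secures; and it needs the E alkene to persist, because a Z vinylketene could lose the C3 hydrogen by a 1,5-shift, so light is limited to wavelengths the diazo ketone absorbs and 30 is present in excess from the start.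

Step 13
Reactants: 35 monosilyl resorcinol
Product: 36 4-[(3R)-5,7-dimethoxy-6-prenylchroman-3-yl]-2-prenylbenzene-1,3-diol
Conditions: Bu4NF, THF, 0 °C
Reagents that add atoms: none
Why: Fluoride cleavage of the aryl silyl ether under conditions that are neither acidic (which would cyclise a prenyl group onto a phenol) nor oxidising.

Step 14
Reactants: 36 resorcinol; 37 potassium nitrosodisulfonate K2[ON(SO3)2]
Product: 38 5-[(3R)-5,7-dimethoxy-6-prenylchroman-3-yl]-2-hydroxy-3-prenylcyclohexa-2,5-diene-1,4-dione (target)
Conditions: 37 (2.5 equiv), KH2PO4 buffer, acetone–H2O, rt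
Reagents that add atoms: potassium nitrosodisulfonate, [K+].[K+].[O]N(S(=O)(=O)[O-])S(=O)(=O)[O-]
Why: Teuber oxidation: one nitrosodisulfonate radical removes a phenolic hydrogen and a second delivers oxygen at the only free activated carbon, C5' (para to the C2' hydroxyl, ortho to the C4' hydroxyl), so either phenol leads to the same hydroxy-para-quinone tautomer. Ring A has no free hydroxyl and is untouched, and the near-neutral buffer protects C3.

## Compound list

1 | 3,5-dimethoxyphenol | COc1cc(O)cc(OC)c1 | starting material
2 | chlorotriisopropylsilane | CC(C)[Si](Cl)(C(C)C)C(C)C | starting material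
3 | (3,5-dimethoxyphenoxy)triisopropylsilane | COc1cc(O[Si](C(C)C)(C(C)C)C(C)C)cc(OC)c1 | intermediate
4 | prenyl bromide (1-bromo-3-methylbut-2-ene) | CC(C)=CCBr | starting material
5 | [2,6-dimethoxy-4-(triisopropylsiloxy)phenyl]lithium | COc1cc(O[Si](C(C)C)(C(C)C)C(C)C)cc(OC)c1[Li] | intermediate (not isolated)
6 | (3,5-dimethoxy-4-prenylphenoxy)triisopropylsilane | COc1cc(O[Si](C(C)C)(C(C)C)C(C)C)cc(OC)c1CC=C(C)C | intermediate
7 | propargyl bromide | C#CCBr | starting material
8 | tetrabutylammonium 3,5-dimethoxy-4-prenylphenoxide | CCCC[N+](CCCC)(CCCC)CCCC.COc1cc([O-])cc(OC)c1CC=C(C)C | intermediate (not isolated)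
9 | 1,3-dimethoxy-2-prenyl-5-(prop-2-ynyloxy)benzene | COc1cc(OCC#C)cc(OC)c1CC=C(C)C | intermediate
10 | 3,5-dimethoxy-4-prenyl-2-(propa-1,2-dienyl)phenol | COc1cc(O)c(C=C=C)c(OC)c1CC=C(C)C | intermediate (not isolated)
11 | 5,7-dimethoxy-6-prenyl-2H-chromene | COc1cc2c(c(OC)c1CC=C(C)C)C=CCO2 | intermediate
12 | bis(pinacolato)diboron | CC1(C)OB(OC1(C)C)B1OC(C)(C)C(C)(C)O1 | starting material
13 | 2-[(3S)-5,7-dimethoxy-6-prenylchroman-3-yl]-4,4,5,5-tetramethyl-1,3,2-dioxaborolane | CC1(C)OB(OC1(C)C)[C@@H]1COc2cc(OC)c(CC=C(C)C)c(OC)c2C1 | intermediate
14 | vinyl bromide | C=CBr | starting material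
15 | lithium (1-bromovinyl)[(3S)-5,7-dimethoxy-6-prenylchroman-3-yl](pinacolato)borate | [Li+].C=C(Br)[B-]1(OC(C)(C)C(C)(C)O1)[C@@H]1COc2cc(OC)c(CC=C(C)C)c(OC)c2C1 | intermediate (not isolated)
16 | (3S)-3-(1-bromovinyl)-5,7-dimethoxy-6-prenylchroman | C=C(Br)[C@@H]1COc2cc(OC)c(CC=C(C)C)c(OC)c2C1 | intermediate
17 | (3R)-3-ethynyl-5,7-dimethoxy-6-prenylchroman | C#C[C@@H]1COc2cc(OC)c(CC=C(C)C)c(OC)c2C1 | intermediate
18 | acetyl chloride | CC(=O)Cl | starting material
19 | chloro{(E)-2-[(3R)-5,7-dimethoxy-6-prenylchroman-3-yl]ethenyl}bis(cyclopentadienyl)zirconium (Cp drawn sigma-bonded) | Cl[Zr](/C=C/[C@@H]1COc2cc(OC)c(CC=C(C)C)c(OC)c2C1)(C1C=CC=C1)C1C=CC=C1 | intermediate (not isolated)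
20 | (E)-4-[(3R)-5,7-dimethoxy-6-prenylchroman-3-yl]but-3-en-2-one | CC(=O)/C=C/[C@@H]1COc2cc(OC)c(CC=C(C)C)c(OC)c2C1 | intermediate
21 | 4-acetamidobenzenesulfonyl azide | CC(=O)Nc1ccc(cc1)S(=O)(=O)N=[N+]=[N-] | starting material
22 | (E)-1,1,1-trifluoro-6-[(3R)-5,7-dimethoxy-6-prenylchroman-3-yl]hex-5-ene-2,4-dione (present as its lithium enolate) | O=C(CC(=O)C(F)(F)F)/C=C/[C@@H]1COc2cc(OC)c(CC=C(C)C)c(OC)c2C1 | intermediate (not isolated)
23 | (E)-1-diazo-4-[(3R)-5,7-dimethoxy-6-prenylchroman-3-yl]but-3-en-2-one | [N-]=[N+]=CC(=O)/C=C/[C@@H]1COc2cc(OC)c(CC=C(C)C)c(OC)c2C1 | intermediate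
24 | 4-methylpent-3-enoic acid | CC(C)=CCC(=O)O | starting material
25 | iodoethane | CCI | starting material
26 | ethyl 4-methylpent-3-enoate | CCOC(=O)CC=C(C)C | intermediate
27 | dibromomethane | BrCBr | starting material
28 | lithium 1,1-dibromo-5-methylhexa-1,4-dien-2-olate | [Li+].[O-]C(CC=C(C)C)=C(Br)Br | intermediate (not isolated)
29 | lithium 5-methylhex-4-en-1-yn-1-olate | [Li+].[O-]C#CCC=C(C)C | intermediate (not isolated)
30 | triisopropyl[(5-methylhex-4-en-1-yn-1-yl)oxy]silane | CC(C)=CCC#CO[Si](C(C)C)(C(C)C)C(C)C | intermediate
31 | (E)-4-[(3R)-5,7-dimethoxy-6-prenylchroman-3-yl]buta-1,3-dien-1-one | O=C=C/C=C/[C@@H]1COc2cc(OC)c(CC=C(C)C)c(OC)c2C1 | intermediate (not isolated)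
32 | 4-{(E)-2-[(3R)-5,7-dimethoxy-6-prenylchroman-3-yl]ethenyl}-2-prenyl-3-(triisopropylsiloxy)cyclobut-2-en-1-one (ring C4 unassigned) | O=C1C(CC=C(C)C)=C(O[Si](C(C)C)(C(C)C)C(C)C)C1/C=C/[C@@H]1COc2cc(OC)c(CC=C(C)C)c(OC)c2C1 | intermediate (not isolated)
33 | (3E,5E)-6-[(3R)-5,7-dimethoxy-6-prenylchroman-3-yl]-2-prenyl-3-(triisopropylsiloxy)hexa-1,3,5-trien-1-one | O=C=C(CC=C(C)C)/C(O[Si](C(C)C)(C(C)C)C(C)C)=C\C=C\[C@@H]1COc2cc(OC)c(CC=C(C)C)c(OC)c2C1 | intermediate (not isolated)
34 | 6-[(3R)-5,7-dimethoxy-6-prenylchroman-3-yl]-2-prenyl-3-(triisopropylsiloxy)cyclohexa-2,4-dien-1-one (ring C6 unassigned) | O=C1C(CC=C(C)C)=C(O[Si](C(C)C)(C(C)C)C(C)C)C=CC1[C@@H]1COc2cc(OC)c(CC=C(C)C)c(OC)c2C1 | intermediate (not isolated)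
35 | 6-[(3R)-5,7-dimethoxy-6-prenylchroman-3-yl]-2-prenyl-3-(triisopropylsiloxy)phenol | CC(C)=CCc1c(O[Si](C(C)C)(C(C)C)C(C)C)ccc(c1O)[C@@H]1COc2cc(OC)c(CC=C(C)C)c(OC)c2C1 | intermediate
36 | 4-[(3R)-5,7-dimethoxy-6-prenylchroman-3-yl]-2-prenylbenzene-1,3-diol | CC(C)=CCc1c(O)ccc(c1O)[C@@H]1COc2cc(OC)c(CC=C(C)C)c(OC)c2C1 | intermediate
37 | potassium nitrosodisulfonate, K2[ON(SO3)2] | [K+].[K+].[O]N(S(=O)(=O)[O-])S(=O)(=O)[O-] | starting material
38 | 5-[(3R)-5,7-dimethoxy-6-prenylchroman-3-yl]-2-hydroxy-3-prenylcyclohexa-2,5-diene-1,4-dione | COc1cc2c(c(OC)c1CC=C(C)C)C[C@H](C1=CC(=O)C(O)=C(CC=C(C)C)C1=O)CO2 | target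

## Step count and least certain steps

Total step count: 14. Longest linear sequence: 12 steps (steps 1–9, then 12–14). The siloxyalkyne branch (steps 10 and 11) joins at step 12.

**Step 12 (key step).**
- Most likely to go wrong: photochemical E/Z isomerisation of the alkene, followed by a 1,5-hydrogen shift from C3 in the Z vinylketene; acylation of the product phenol by unreacted ketene; and competitive light absorption by the dimethoxyarene. Each drains material before the [2+2] event.
- Fallback (sets out from alkyne 17 and siloxyalkyne 30; returns at vinylcyclobutenone 32 and hence 35): the four-membered ring is assembled without light. Chloroketene, generated from chloroacetyl chloride and Et3N in the presence of 30, should add with the same polarity-controlled orientation to give 4-chloro-2-prenyl-3-(triisopropylsiloxy)cyclobut-2-en-1-one F1. Alkenylzirconocene 19, made from 17 as in step 8, is then coupled with F1 under zerovalent palladium catalysis (PdCl2(PhCN)2, tri(2-furyl)phosphine, dioxane, 50–80 °C). This is a known route to 4-alkenylcyclobutenones, which open and electrocyclise to the phenol at the coupling temperature.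

**Step 5.**
- Most likely to go wrong: slow borylcupration and poor facial selectivity, because the peri methoxy group at C5 crowds C4 and the electron-rich arene stabilises a benzylic copper species poorly.
- Fallback (from 11, back to 13): stoichiometric asymmetric hydroboration. Diisopinocampheylborane from (+)-alpha-pinene, the antipode expected to be right by analogy with simple cis-alkenes, adds boron at C3 to give B-[(3S)-chroman-3-yl]diisopinocampheylborane F2. Acetaldehyde releases the terpene groups to give diethyl boronate F3, and pinacol converts F3 into 13.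

**Step 6.**
- Most likely to go wrong: decomposition of the alpha-bromovinyl carbenoid before boron captures it; consumption of iodine by the prenyl group or by ring A; and, less likely, fragmentation of the ate complex by loss of the beta-aryloxide.
- Fallback (from 13, back to enone 20, bypassing steps 6–8): Matteson homologation with LiCH2Cl (from ICH2Cl and n-BuLi, −78 °C) gives 2-{[(3S)-5,7-dimethoxy-6-prenylchroman-3-yl]methyl}-4,4,5,5-tetramethyl-1,3,2-dioxaborolane F4 with retention. NaBO3·4H2O oxidation gives [(3R)-5,7-dimethoxy-6-prenylchroman-3-yl]methanol F5. Dess–Martin oxidation gives (3S)-5,7-dimethoxy-6-prenylchromane-3-carbaldehyde F6, which is used at once with Ph3P=CHC(O)CH3 in a neutral, E-selective Wittig reaction to reach 20. The price is the configurational lability of F6.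

**Step 11.**
- Most likely to go wrong: deprotonation of the doubly activated alpha-methylene of 26 (allylic and next to the ester) competing with acyl substitution, leading to recovered or conjugated ester instead of the ynolate.
- Fallback (from prenyl bromide 4, back to ynolate 29 and hence 30): the ynolate is made by oxidation instead of homologation. Copper-catalysed coupling of 4 with HC≡CMgBr (CuCl, THF) gives 5-methylhex-4-en-1-yne F7. n-BuLi gives its lithium acetylide F8. Oxygen transfer from LiOOt-Bu (from t-BuOOH and LiN(SiMe3)2) converts F8 into 29, which is silylated with 2 as before.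

**Step 14.**
- Most likely to go wrong: over-oxidation or oxidative coupling of the very electron-rich free resorcinol through ortho-quinone intermediates, and oxidative cyclisation of the C3' prenyl group onto a neighbouring oxygen.
- Fallback (from 35, back to 38, replacing steps 13 and 14): the order is reversed so that only one phenol is free. PhI(OAc)2 in MeCN–H2O at 0 °C oxidises the C2' phenol of 35 at its free para position to give 5-[(3R)-5,7-dimethoxy-6-prenylchroman-3-yl]-3-prenyl-2-(triisopropylsiloxy)-1,4-benzoquinone F9. The vinylogous silyl ester is then cleaved with HF·pyridine to give 38.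

## Further compounds

F1 | step 12 | 4-chloro-2-prenyl-3-(triisopropylsiloxy)cyclobut-2-en-1-one | O=C1C(CC=C(C)C)=C(O[Si](C(C)C)(C(C)C)C(C)C)C1Cl
F2 | step 5 | B-[(3S)-5,7-dimethoxy-6-prenylchroman-3-yl]diisopinocampheylborane (terpene groups from (+)-alpha-pinene) | C[C@H]1[C@@H](C[C@@H]2C[C@H]1C2(C)C)B([C@@H]3C[C@@H]4C[C@H]([C@H]3C)C4(C)C)[C@@H]5COc6cc(OC)c(CC=C(C)C)c(OC)c6C5
F3 | step 5 | diethyl [(3S)-5,7-dimethoxy-6-prenylchroman-3-yl]boronate | CCOB(OCC)[C@@H]1COc2cc(OC)c(CC=C(C)C)c(OC)c2C1
F4 | step 6 | 2-{[(3S)-5,7-dimethoxy-6-prenylchroman-3-yl]methyl}-4,4,5,5-tetramethyl-1,3,2-dioxaborolane | CC1(C)OB(C[C@@H]2COc3cc(OC)c(CC=C(C)C)c(OC)c3C2)OC1(C)C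
F5 | step 6 | [(3R)-5,7-dimethoxy-6-prenylchroman-3-yl]methanol | OC[C@@H]1COc2cc(OC)c(CC=C(C)C)c(OC)c2C1
F6 | step 6 | (3S)-5,7-dimethoxy-6-prenylchromane-3-carbaldehyde | O=C[C@@H]1COc2cc(OC)c(CC=C(C)C)c(OC)c2C1
F7 | step 11 | 5-methylhex-4-en-1-yne | C#CCC=C(C)C
F8 | step 11 | (5-methylhex-4-en-1-yn-1-yl)lithium | [Li]C#CCC=C(C)C
F9 | step 14 | 5-[(3R)-5,7-dimethoxy-6-prenylchroman-3-yl]-3-prenyl-2-(triisopropylsiloxy)cyclohexa-2,5-diene-1,4-dione | O=C1C=C([C@@H]2COc3cc(OC)c(CC=C(C)C)c(OC)c3C2)C(=O)C(CC=C(C)C)=C1O[Si](C(C)C)(C(C)C)C(C)C
A1 | alternative 1 | 4,4,5,5-tetramethyl-2-vinyl-1,3,2-dioxaborolane | C=CB1OC(C)(C)C(C)(C)O1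
A2 | alternative 1 | (2,4,5-trimethoxy-3-prenylphenyl)lithium | [Li]c1cc(OC)c(OC)c(CC=C(C)C)c1OC
A3 | alternative 1 | 2,4-dimethoxy-6-(methoxymethoxy)-3-prenylphenyl trifluoromethanesulfonate | COCOc1cc(OC)c(CC=C(C)C)c(OC)c1OS(=O)(=O)C(F)(F)F
A4 | alternative 1 | secondary pinacol boronate bearing the ring A benzyl group and the ring B aryl group, boron at the future C3 | COCOc1cc(OC)c(CC=C(C)C)c(OC)c1C[C@H](c1cc(OC)c(OC)c(CC=C(C)C)c1OC)B1OC(C)(C)C(C)(C)O1
A5 | alternative 2 | 2-methoxy-3-prenyl-1,4-benzoquinone | COC1=C(CC=C(C)C)C(=O)C=CC1=O
A6 | alternative 2 | cis-(6aR,11aR)-pterocarpan with a free phenol para to the furan oxygen | COc1cc2c(c(OC)c1CC=C(C)C)[C@@H]1Oc3c(CC=C(C)C)c(OC)c(O)cc3[C@@H]1CO2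
A7 | alternative 3 | 2-(2,4,5-trimethoxy-3-prenylphenyl)acetaldehyde | O=CCc1cc(OC)c(OC)c(CC=C(C)C)c1OC
A8 | alternative 3 | 3,5-dimethoxy-4-prenyl-2-[(4-methylphenylsulfonyl)methyl]phenol | Cc1ccc(cc1)S(=O)(=O)Cc1c(O)cc(OC)c(CC=C(C)C)c1OC
A9 | alternative 3 | 3,5-dimethoxy-6-methylidene-4-prenylcyclohexa-2,4-dien-1-one | C=C1C(=O)C=C(OC)C(CC=C(C)C)=C1OC
A10 | alternative 3 | 3-(2,4,5-trimethoxy-3-prenylphenyl)-5,7-dimethoxy-6-prenylchroman-2-ol, C3 configured, anomeric mixture | COc1cc2c(c(OC)c1CC=C(C)C)C[C@H](c1cc(OC)c(OC)c(CC=C(C)C)c1OC)C(O)O2
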